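The isoflavone is cut at the C4–C4a bond of ring C. A 3-aryloxy-2-arylacrylic acid that already carries the O1–C2=C3 unit and ring B delivers its carboxyl carbon to ring A in an intramolecular Friedel–Crafts acylation, which closes the pyranone in one operation. The step exploits the position of C4a: ortho to O1 and para to the C7 methoxy group, it is the most nucleophilic unhindered CH of ring A. The precursor is the (Z)-acrylic acid built from 4-isopropoxy-3-methoxyphenol and the enol tosylate of formylated methyl (2,4,5-trimethoxyphenyl)acetate. The isopropyl ether masks the C6 hydroxyl and is removed last with BCl3.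

Key step: step 9

Assumption: the vinylic substitution of step 7 is expected to retain the Z geometry; any E isomer formed there is harmless, because the strongly acidic medium of step 9 interconverts the two alkene isomers before ring closure.

Step 1
Reactants: 1 2',4',5'-trimethoxyacetophenone
Product: 3 (2,4,5-trimethoxyphenyl)acetic acid, via 1-(morpholin-4-yl)-2-(2,4,5-trimethoxyphenyl)ethane-1-thione 2 (not isolated)
Conditions: S8, morpholine, p-toluenesulfonic acid monohydrate (cat.), 130 °C; then aq NaOH, benzyltriethylammonium chloride (cat.), 100 °C; then HCl to pH 2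
Reagents that add atoms: water, O (both oxygens of the CO2H group); for intermediate 2 only: sulfur, S1SSSSSSS1; morpholine, C1COCCN1
Why: Willgerodt–Kindler reaction, in which the enamine of the aryl methyl ketone is thiolated and the oxidation level moves to the terminal carbon to give the thioamide, which is hydrolysed in the same flask; aryl methyl ethers tolerate both stages.

Step 2
Reactants: 3 (2,4,5-trimethoxyphenyl)acetic acid
Product: 4 methyl (2,4,5-trimethoxyphenyl)acetate
Conditions: MeOH, H2SO4 (cat.), reflux
Reagents that add atoms: methanol, CO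
Why: Fischer esterification driven by the large excess of methanol; no other group in the molecule reacts.

Step 3
Reactants: 4 methyl (2,4,5-trimethoxyphenyl)acetate; 5 methyl formate
Product: 6 methyl (Z)-3-hydroxy-2-(2,4,5-trimethoxyphenyl)prop-2-enoate (enol form of the α-formyl ester, OH cis to CO2Me)
Conditions: NaH, THF, 0 °C to rt; then cold aq HCl
Reagents that add atoms: none
Why: Crossed Claisen condensation (formylation) of the ester enolate with the non-enolisable formate, pulled forward by deprotonation of the acidic product, which rests after acidification as the hydrogen-bonded Z enol.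

Step 4
Reactants: 6 methyl (Z)-3-hydroxy-2-(2,4,5-trimethoxyphenyl)prop-2-enoate
Product: 7 methyl (Z)-3-(tosyloxy)-2-(2,4,5-trimethoxyphenyl)prop-2-enoate (OTs cis to CO2Me)
Conditions: TsCl, N-methylimidazole, LiOH, CH2Cl2, 0 °C to rt
Reagents that add atoms: p-toluenesulfonyl chloride, Cc1ccc(cc1)S(Cl)(=O)=O
Why: O-Sulfonylation of the enolate by the N-sulfonylimidazolium salt; the lithium chelate between enolate oxygen and ester carbonyl fixes the Z geometry, so the tosyloxy group should end up cis to CO2Me.

Step 5
Reactants: 8 vanillin (4-hydroxy-3-methoxybenzaldehyde)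
Product: 9 4-isopropoxy-3-methoxybenzaldehyde
Conditions: 2-bromopropane, K2CO3, DMF, 70 °C
Reagents that add atoms: 2-bromopropane, CC(C)Br
Why: Williamson ether synthesis on the only acidic OH, with the secondary bromide in excess to offset elimination.

Step 6
Reactants: 9 4-isopropoxy-3-methoxybenzaldehyde
Product: 11 4-isopropoxy-3-methoxyphenol, via 4-isopropoxy-3-methoxyphenyl formate 10 (not isolated)
Conditions: mCPBA, CH2Cl2, rt; then K2CO3 (cat.), MeOH, rt
Reagents that add atoms: mCPBA (3-chloroperoxybenzoic acid), OOC(=O)c1cccc(Cl)c1
Why: Baeyer–Villiger oxidation in which the electron-rich aryl group migrates in the Criegee intermediate, followed by mild methanolysis of the aryl formate to the phenol.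

Step 7
Reactants: 7 methyl (Z)-3-(tosyloxy)-2-(2,4,5-trimethoxyphenyl)prop-2-enoate; 11 4-isopropoxy-3-methoxyphenol
Product: 12 methyl (Z)-3-(4-isopropoxy-3-methoxyphenoxy)-2-(2,4,5-trimethoxyphenyl)prop-2-enoate (aryloxy cis to CO2Me)
Conditions: Cs2CO3, MeCN, rt to 50 °C
Reagents that add atoms: none
Why: Nucleophilic vinylic substitution by addition–elimination, in which the phenoxide adds to C3 of the acceptor-activated enol tosylate and the ester-stabilised carbanion expels tosylate faster than it rotates, so the Z geometry should be kept.

Step 8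
Reactants: 12 methyl (Z)-3-(4-isopropoxy-3-methoxyphenoxy)-2-(2,4,5-trimethoxyphenyl)prop-2-enoate
Product: 13 (Z)-3-(4-isopropoxy-3-methoxyphenoxy)-2-(2,4,5-trimethoxyphenyl)prop-2-enoic acid
Conditions: LiOH·H2O, THF/H2O (no alcohol cosolvent), rt; then cold 1 M HCl to pH 3
Reagents that add atoms: water (delivered as LiOH·H2O), O
Why: Saponification by acyl–oxygen cleavage under mild conditions, as is usual for 3-aryloxyacrylates; alcohol is left out so that no alkoxide can exchange the aryloxy group at C3.

Step 9
Reactants: 13 (Z)-3-(4-isopropoxy-3-methoxyphenoxy)-2-(2,4,5-trimethoxyphenyl)prop-2-enoic acid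
Product: 14 6-isopropoxy-7-methoxy-3-(2,4,5-trimethoxyphenyl)-4H-chromen-4-one
Conditions: P2O5 in MeSO3H (Eaton's reagent, 7.7 wt%), dilute, 20 °C; poured onto ice
Reagents that add atoms: none
Why: P2O5/MeSO3H converts the carboxylic acid into a mixed anhydride or acylium ion, which attacks the aryloxy ring at the CH ortho to the ether oxygen in an electrophilic aromatic substitution, and proton loss from the arenium ion completes the C4–C4a bond. The closest known reaction is the acid-mediated cyclodehydration of 3-aryloxyacrylic acids to chromones, an intramolecular Friedel–Crafts acylation. Ring C closes in a 6-exo-trig mode with respect to the activated carbonyl (6-exo-dig if the free acylium ion reacts), and no stereocenter is formed. The step needs regioselectivity between the two CH groups ortho to the ether oxygen: the one that becomes C4a is para to the methoxy group and unhindered, whereas the later C8 sits between O1 and the methoxy-bearing C7 and has only ortho activation. It also needs the carboxyl group cis to the aryloxy group, which the Z acid supplies, and an E isomer would reach that geometry by reversible protonation at C2, which turns C2–C3 into a single bond in the C3 oxocarbenium ion. Ring B is no competitor because its ortho carbons could only close a four-membered ring, and dilution at room temperature should keep the isopropyl ether intact and intermolecular acylation slow.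

Step 10
Reactants: 14 6-isopropoxy-7-methoxy-3-(2,4,5-trimethoxyphenyl)-4H-chromen-4-one
Product: 15 6-hydroxy-7-methoxy-3-(2,4,5-trimethoxyphenyl)-4H-chromen-4-one (target)
Conditions: BCl3 (1 M in CH2Cl2, excess), CH2Cl2, −78 to 0 °C; then H2O
Reagents that add atoms: none
Why: Lewis-acid dealkylation in which BCl3 coordinates the ether oxygen and the secondary isopropyl group leaves as 2-chloropropane far faster than any methyl group, none of which sits peri to the C4 carbonyl where chelation would assist its loss.

Compound list
1 | 2',4',5'-trimethoxyacetophenone | CC(=O)c1cc(OC)c(OC)cc1OC | starting material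
2 | 1-(morpholin-4-yl)-2-(2,4,5-trimethoxyphenyl)ethane-1-thione | S=C(Cc1cc(OC)c(OC)cc1OC)N1CCOCC1 | intermediate
3 | (2,4,5-trimethoxyphenyl)acetic acid | OC(=O)Cc1cc(OC)c(OC)cc1OC | intermediate
4 | methyl (2,4,5-trimethoxyphenyl)acetate | COC(=O)Cc1cc(OC)c(OC)cc1OC | intermediate
5 | methyl formate | COC=O | starting material
6 | methyl (Z)-3-hydroxy-2-(2,4,5-trimethoxyphenyl)prop-2-enoate | O/C=C(\C(=O)OC)c1cc(OC)c(OC)cc1OC | intermediate
7 | methyl (Z)-3-(tosyloxy)-2-(2,4,5-trimethoxyphenyl)prop-2-enoate | Cc1ccc(cc1)S(=O)(=O)O/C=C(\C(=O)OC)c1cc(OC)c(OC)cc1OC | intermediate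
8 | vanillin | COc1cc(C=O)ccc1O | starting material
9 | 4-isopropoxy-3-methoxybenzaldehyde | CC(C)Oc1ccc(C=O)cc1OC | intermediate
10 | 4-isopropoxy-3-methoxyphenyl formate | CC(C)Oc1ccc(OC=O)cc1OC | intermediate
11 | 4-isopropoxy-3-methoxyphenol | CC(C)Oc1ccc(O)cc1OC | intermediate
12 | methyl (Z)-3-(4-isopropoxy-3-methoxyphenoxy)-2-(2,4,5-trimethoxyphenyl)prop-2-enoate | CC(C)Oc1ccc(O/C=C(\C(=O)OC)c2cc(OC)c(OC)cc2OC)cc1OC | intermediate
13 | (Z)-3-(4-isopropoxy-3-methoxyphenoxy)-2-(2,4,5-trimethoxyphenyl)prop-2-enoic acid | CC(C)Oc1ccc(O/C=C(\C(O)=O)c2cc(OC)c(OC)cc2OC)cc1OC | intermediate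
14 | 6-isopropoxy-7-methoxy-3-(2,4,5-trimethoxyphenyl)-4H-chromen-4-one | COc1cc2occ(-c3cc(OC)c(OC)cc3OC)c(=O)c2cc1OC(C)C | intermediate
15 | 6-hydroxy-7-methoxy-3-(2,4,5-trimethoxyphenyl)-4H-chromen-4-one | COc1cc2occ(-c3cc(OC)c(OC)cc3OC)c(=O)c2cc1O | target

Total step count: 10
Longest linear sequence: 8 steps (steps 1, 2, 3, 4, 7, 8, 9, 10, from compound 1); the vanillin branch (steps 5 and 6) joins at step 7.

Steps most likely to fail

Step 9. In the strong acid the isopropyl group may be lost before the ring closes. Ring B, which is very electron-rich, may be sulfonylated or acylated intermolecularly. The aryl vinyl ether may also fragment and recombine through carbon towards a coumarin. Fallback: the route sets out from phenol 11 and acid 3 and abandons the C4–C4a closure. Friedel–Crafts acylation of 11 with 3 in BF3·OEt2 at about 70 °C should place the arylacetyl group ortho to the hydroxyl and para to the methoxy group. This should give the deoxybenzoin 1-(2-hydroxy-5-isopropoxy-4-methoxyphenyl)-2-(2,4,5-trimethoxyphenyl)ethan-1-one F1. Heating F1 with N,N-dimethylformamide dimethyl acetal should insert C2 and close ring C through O1–C2, and the sequence comes back to the route at 14.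

Step 7. The phenoxide may attack the sulfur of the tosylate instead of C3, which transfers the sulfonyl group and returns the enolate of 6. Rotation in the carbanion may also erode the alkene geometry. Fallback: the route sets out from 6 and replaces the sulfonate by a halide that has no second electrophilic centre. Oxalyl chloride with catalytic N,N-dimethylformamide in CH2Cl2 at 0 °C should convert the enol into methyl (Z)-3-chloro-2-(2,4,5-trimethoxyphenyl)prop-2-enoate F2. Displacement of chloride by phenol 11 with K2CO3 in DMF comes back to the route at 12.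

Step 8. Hydroxide may add to C3 and expel the phenoxide, the reverse of step 7, in competition with slow attack at the hindered, donor-deactivated ester carbonyl. Fallback: the route sets out from acid 3 and carries an ester that is removed by acid, so that no hydroxide meets the aryloxyacrylate. The sequence runs as follows and comes back to the route at 13:
- Boc2O with catalytic 4-(dimethylamino)pyridine in tert-butanol should give tert-butyl (2,4,5-trimethoxyphenyl)acetate F3.
- Formylation with methyl formate 5 and KOtBu in THF should give tert-butyl (Z)-3-hydroxy-2-(2,4,5-trimethoxyphenyl)prop-2-enoate F4.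
- TsCl, N-methylimidazole and LiOH should give tert-butyl (Z)-3-(tosyloxy)-2-(2,4,5-trimethoxyphenyl)prop-2-enoate F5.
- Phenol 11 with Cs2CO3 in MeCN should give tert-butyl (Z)-3-(4-isopropoxy-3-methoxyphenoxy)-2-(2,4,5-trimethoxyphenyl)prop-2-enoate F6.
- CF3CO2H in CH2Cl2 at 0 °C should cleave the tert-butyl ester with loss of isobutene to give 13.

Further compounds
F1 | step 9 | 1-(2-hydroxy-5-isopropoxy-4-methoxyphenyl)-2-(2,4,5-trimethoxyphenyl)ethan-1-one | CC(C)Oc1cc(C(=O)Cc2cc(OC)c(OC)cc2OC)c(O)cc1OC
F2 | step 7 | methyl (Z)-3-chloro-2-(2,4,5-trimethoxyphenyl)prop-2-enoate | Cl/C=C(\C(=O)OC)c1cc(OC)c(OC)cc1OC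
F3 | step 8 | tert-butyl (2,4,5-trimethoxyphenyl)acetate | CC(C)(C)OC(=O)Cc1cc(OC)c(OC)cc1OC
F4 | step 8 | tert-butyl (Z)-3-hydroxy-2-(2,4,5-trimethoxyphenyl)prop-2-enoate | O/C=C(\C(=O)OC(C)(C)C)c1cc(OC)c(OC)cc1OC
F5 | step 8 | tert-butyl (Z)-3-(tosyloxy)-2-(2,4,5-trimethoxyphenyl)prop-2-enoate | Cc1ccc(cc1)S(=O)(=O)O/C=C(\C(=O)OC(C)(C)C)c1cc(OC)c(OC)cc1OC
F6 | step 8 | tert-butyl (Z)-3-(4-isopropoxy-3-methoxyphenoxy)-2-(2,4,5-trimethoxyphenyl)prop-2-enoate | CC(C)Oc1ccc(O/C=C(\C(=O)OC(C)(C)C)c2cc(OC)c(OC)cc2OC)cc1OC
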